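**Retrosynthetic overview**
1. Feature used: on ring A of the flavanone half, O1 is bonded to C8a, the C4 carbonyl carbon to the adjacent C4a, and the C5 oxygen stands next to C4a. A 3-alkoxybenzyne hands exactly this array to an oxygen nucleophile and an acyl electrophile held in one chain.
2. After global O-debenzylation, O1–C8a and C4–C4a are cut together. This gives 3,5-bis(benzyloxy)benzyne and an anti beta-oxy methyl ester that already carries C2, C3, the 4-oxyphenyl group and the whole flavone.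
3. C2–C3 is cut by an auxiliary-controlled anti-aldol between a flavon-3-ylacetyl imide and 4-(benzyloxy)benzaldehyde, which sets both stereocentres.
4. The flavone goes back to a 1,3-diketone (aroylation of di-O-benzylphloracetophenone) that is C-alkylated with a bromoacetyl unit and cyclodehydrated. The aryne precursor comes from 3,5-bis(benzyloxy)phenol.
5. Ring order: the flavone pyranone ring first, then flavanone ring C, closed in the same operation that attaches ring A.

Key step: step 12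

Assumption: the MgCl2-catalysed anti-aldol of the flavonylacetyl imide is taken to follow the facial sense known for the propionyl imide of the same auxiliary (aldehyde enters the chelated Z-enolate on the face away from the benzyl group), so the (S)-auxiliary is assigned to the (2R,3S) adduct; if a check on the adduct shows the opposite sense, the (R)-auxiliary is used in the same steps.

Step 1
Reactants: 1 2,4,6-trihydroxyacetophenone
Product: 2 1-[2,4-bis(benzyloxy)-6-hydroxyphenyl]ethan-1-one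
Conditions: BnBr (2.1 equiv), K2CO3, DMF, 23 to 60 °C
Reagents that add atoms: benzyl bromide, BrCc1ccccc1
Why: Williamson ether synthesis in which the hydroxyl hydrogen-bonded to the acetyl carbonyl is the least reactive and should stay free when only two equivalents of halide are offered.

Step 2
Reactants: 2 1-[2,4-bis(benzyloxy)-6-hydroxyphenyl]ethan-1-one, 3 4-(benzyloxy)benzoyl chloride
Product: 4 1-[2,4-bis(benzyloxy)-6-hydroxyphenyl]-3-[4-(benzyloxy)phenyl]propane-1,3-dione
Conditions: LiN(SiMe3)2 (3.3 equiv), THF, −78 to −10 °C; 3, −78 to 23 °C; 1 M HCl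
Reagents that add atoms: none
Why: Claisen-type C-aroylation of the lithium phenoxide–enolate (a one-flask form of the Baker–Venkataraman sequence), in which any O-aroylated material is carried to the same diketone by the excess base.

Step 3
Reactants: 5 (S)-4-benzyl-1,3-oxazolidin-2-one, 6 bromoacetyl bromide
Product: 7 (4S)-4-benzyl-3-(bromoacetyl)-1,3-oxazolidin-2-one
Conditions: n-BuLi, THF, −78 °C; 6, −78 to 0 °C
Reagents that add atoms: none
Why: Standard N-acylation of a lithiated Evans auxiliary, where substitution at the acyl bromide is far faster than at the alkyl bromide and the auxiliary stereocentre is untouched.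

Step 4
Reactants: 4 1-[2,4-bis(benzyloxy)-6-hydroxyphenyl]-3-[4-(benzyloxy)phenyl]propane-1,3-dione, 7 (4S)-4-benzyl-3-(bromoacetyl)-1,3-oxazolidin-2-one
Product: 9 (4S)-4-benzyl-3-({5,7-bis(benzyloxy)-2-[4-(benzyloxy)phenyl]-4-oxo-4H-chromen-3-yl}acetyl)-1,3-oxazolidin-2-one, via C-alkylated diketone 8 (not isolated)
Conditions: K2CO3, acetone, 0 to 23 °C; filter, concentrate; p-TsOH·H2O (0.2 equiv), toluene, 80 °C
Reagents that add atoms: none
Why: C-alkylation of a beta-diketone enolate by a soft alpha-bromo carbonyl electrophile, then acid-catalysed cyclodehydration (closing stage of the Baker–Venkataraman flavone synthesis) in which the phenol adds to the aroyl carbonyl and water is lost, so the branching stereocentre of 8 disappears.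

Step 5
Reactants: 9 (4S)-4-benzyl-3-({5,7-bis(benzyloxy)-2-[4-(benzyloxy)phenyl]-4-oxo-4H-chromen-3-yl}acetyl)-1,3-oxazolidin-2-one, 10 4-(benzyloxy)benzaldehyde
Product: 12 (4S)-4-benzyl-3-[(2R,3S)-2-{5,7-bis(benzyloxy)-2-[4-(benzyloxy)phenyl]-4-oxo-4H-chromen-3-yl}-3-[4-(benzyloxy)phenyl]-3-hydroxypropanoyl]-1,3-oxazolidin-2-one, via O-trimethylsilyl aldol adduct 11 (not isolated)
Conditions: MgCl2 (0.2 equiv), Et3N, Me3SiCl, EtOAc, 23 °C; then CF3CO2H (cat.), MeOH, 0 °C
Reagents that add atoms: chlorotrimethylsilane, C[Si](C)(C)Cl (its silyl group is present in 11 only and is lost again before 12)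
Why: Evans MgCl2-catalysed anti-aldol reaction: soft enolisation gives the chelated Z-enolate, the non-enolisable electron-rich aldehyde adds on the face away from the auxiliary benzyl group to set propanoyl C2 (R, later flavanone C3) and, through the anti-selective transition state, C3 (S, later flavanone C2), silylation of the aldolate makes the addition irreversible, and minor diastereomers remain separable while the auxiliary is attached.

Step 6
Reactants: 12 (4S)-4-benzyl-3-[(2R,3S)-2-{5,7-bis(benzyloxy)-2-[4-(benzyloxy)phenyl]-4-oxo-4H-chromen-3-yl}-3-[4-(benzyloxy)phenyl]-3-hydroxypropanoyl]-1,3-oxazolidin-2-one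
Product: 14 (2R,3S)-2-{5,7-bis(benzyloxy)-2-[4-(benzyloxy)phenyl]-4-oxo-4H-chromen-3-yl}-3-[4-(benzyloxy)phenyl]-3-hydroxypropanoic acid, via peroxy acid 13 (not isolated)
Conditions: LiOH, H2O2, THF–H2O (3:1), 0 °C; Na2SO3; 1 M HCl to pH 3
Reagents that add atoms: hydrogen peroxide, OO
Why: Hydroperoxide cleavage of an Evans imide, in which the small, weakly basic LiOOH attacks the exocyclic carbonyl even of hindered imides, should cause neither epimerisation nor retro-aldol cleavage at 0 °C, and sulfite reduces the peroxy acid to the acid.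

Step 7
Reactants: 14 (2R,3S)-2-{5,7-bis(benzyloxy)-2-[4-(benzyloxy)phenyl]-4-oxo-4H-chromen-3-yl}-3-[4-(benzyloxy)phenyl]-3-hydroxypropanoic acid
Product: 15 methyl (2R,3S)-2-{5,7-bis(benzyloxy)-2-[4-(benzyloxy)phenyl]-4-oxo-4H-chromen-3-yl}-3-[4-(benzyloxy)phenyl]-3-hydroxypropanoate
Conditions: MeI, KHCO3, DMF, 23 °C
Reagents that add atoms: iodomethane, CI
Why: SN2 O-alkylation of the carboxylate, with a base too weak to deprotonate the alcohol or the C–H next to the carboxyl group, so both stereocentres are kept.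

Step 8
Reactants: 15 methyl (2R,3S)-2-{5,7-bis(benzyloxy)-2-[4-(benzyloxy)phenyl]-4-oxo-4H-chromen-3-yl}-3-[4-(benzyloxy)phenyl]-3-hydroxypropanoate
Product: 16 methyl (2R,3S)-2-{5,7-bis(benzyloxy)-2-[4-(benzyloxy)phenyl]-4-oxo-4H-chromen-3-yl}-3-[4-(benzyloxy)phenyl]-3-[(trimethylsilyl)oxy]propanoate
Conditions: Me3SiCl, imidazole, CH2Cl2, 0 °C
Reagents that add atoms: chlorotrimethylsilane, C[Si](C)(C)Cl
Why: Silyl ether formation, which removes the one O–H proton that would quench the aryl anion of step 12 and turns the oxygen into a nucleophile that only fluoride unmasks.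

Step 9
Reactants: 17 3,5-bis(benzyloxy)phenol
Product: 18 3,5-bis(benzyloxy)-2-bromophenol
Conditions: NBS (1.0 equiv), CH2Cl2, −78 to 0 °C
Reagents that add atoms: N-bromosuccinimide, O=C1CCC(=O)N1Br
Why: Electrophilic aromatic bromination, expected at the position between OH and OBn because it is less crowded than the position between the two benzyloxy groups and is statistically doubled.

Step 10
Reactants: 18 3,5-bis(benzyloxy)-2-bromophenol
Product: 19 [3,5-bis(benzyloxy)-2-bromophenoxy]trimethylsilane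
Conditions: (Me3Si)2NH, THF, 65 °C
Reagents that add atoms: hexamethyldisilazane, C[Si](C)(C)N[Si](C)(C)C
Why: O-silylation of a phenol with hexamethyldisilazane, which needs no added base and leaves only a volatile by-product.

Step 11
Reactants: 19 [3,5-bis(benzyloxy)-2-bromophenoxy]trimethylsilane
Product: 21 3,5-bis(benzyloxy)-2-(trimethylsilyl)phenyl trifluoromethanesulfonate, via lithium silylphenoxide 20 (not isolated)
Conditions: n-BuLi, THF, −78 °C; then Tf2O, −78 to 0 °C
Reagents that add atoms: trifluoromethanesulfonic anhydride, O=S(=O)(OS(=O)(=O)C(F)(F)F)C(F)(F)F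
Why: Bromine–lithium exchange, O-to-C silyl migration (retro-Brook rearrangement) and triflation of the phenoxide, the standard entry to Kobayashi aryne precursors, with exchange at −78 °C faster than benzylic lithiation.

Step 12
Reactants: 16 methyl (2R,3S)-2-{5,7-bis(benzyloxy)-2-[4-(benzyloxy)phenyl]-4-oxo-4H-chromen-3-yl}-3-[4-(benzyloxy)phenyl]-3-[(trimethylsilyl)oxy]propanoate, 21 3,5-bis(benzyloxy)-2-(trimethylsilyl)phenyl trifluoromethanesulfonate
Product: 24 (2S,3R)-5,7-bis(benzyloxy)-2-[4-(benzyloxy)phenyl]-3-{5,7-bis(benzyloxy)-2-[4-(benzyloxy)phenyl]-4-oxo-4H-chromen-3-yl}-2,3-dihydro-4H-chromen-4-one, via 3,5-bis(benzyloxy)benzyne 22 (not isolated), via caesium aryl anion 23 (not isolated)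
Conditions: 16 and 21 (2 equiv) premixed; CsF (4 equiv), 18-crown-6 (0.5 equiv), THF, 0 to 23 °C, closed flask
Reagents that add atoms: none
Why: Proposed new method: attack of fluoride on the aryl–SiMe3 group of 21 with loss of triflate generates aryne 22, fluoride (later the expelled methoxide) activates the O–SiMe3 bond of 16, the oxygen on the future C2 adds to the aryne carbon remote from the flanking benzyloxy group, and aryl anion 23 substitutes methoxide at the ester carbonyl, so that O1–C8a and C4–C4a form in one operation. Nearest precedents: arynes combine with methyl salicylates or methyl anthranilates to give xanthones or acridones by the same arylation-then-acylation order of events, and carboxylic acids add across arynes to give ortho-hydroxyaryl ketones; new here are the secondary benzylic, aliphatic oxygen nucleophile and the non-aromatic ester as acyl acceptor. Ring C closes by 6-exo-trig acyl substitution (overall a formal [4+2] annulation) through a chair-like array in which the anti configuration of 16 lets the C2 aryl and C3 flavonyl groups both lie equatorial. No stereocentre is created: the C2–O bond is never broken, C3 comes from the aldol step, and because 2,3-trans is also the more stable arrangement at the enolisable C3, any epimerisation there corrects itself. The regioselectivity needed (oxygen on C8a, acyl on C4a) rests on the benzyloxy group next to the triple bond, which bends the aryne so that the remote carbon is the more linear and more electrophilic one and places the carbanion beside an inductively withdrawing oxygen. The chemoselectivity needed (acylation of 23 rather than protonation, no retro-aldol cleavage, no E1cB opening of 24) is sought by using the silyl ether instead of free alcohol 15, whose proton would quench 23, by the aprotic solvent and low temperature, and by silyl transfer to the expelled methoxide (MeOSiMe3), so that no strong base accumulates.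

Step 13
Reactants: 24 (2S,3R)-5,7-bis(benzyloxy)-2-[4-(benzyloxy)phenyl]-3-{5,7-bis(benzyloxy)-2-[4-(benzyloxy)phenyl]-4-oxo-4H-chromen-3-yl}-2,3-dihydro-4H-chromen-4-one
Product: 25 (2S,3R)-5,7-dihydroxy-3-[5,7-dihydroxy-2-(4-hydroxyphenyl)-4-oxo-4H-chromen-3-yl]-2-(4-hydroxyphenyl)-2,3-dihydro-4H-chromen-4-one (CNP0208264.1)
Conditions: H2 (1 atm), 10% Pd/C, THF–MeOH (1:1), 23 °C
Reagents that add atoms: none
Why: Catalytic hydrogenolysis of six aryl benzyl ethers under neutral conditions, which should leave the tetrasubstituted chromone double bond, both donor-deactivated aryl ketones and the configurations at C2 and C3 untouched.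

**Compound list**
1 | 2,4,6-trihydroxyacetophenone | CC(=O)c1c(O)cc(O)cc1O | starting material
2 | 1-[2,4-bis(benzyloxy)-6-hydroxyphenyl]ethan-1-one | CC(=O)c1c(O)cc(OCc2ccccc2)cc1OCc1ccccc1 | intermediate
3 | 4-(benzyloxy)benzoyl chloride | O=C(Cl)c1ccc(OCc2ccccc2)cc1 | starting material
4 | 1-[2,4-bis(benzyloxy)-6-hydroxyphenyl]-3-[4-(benzyloxy)phenyl]propane-1,3-dione (drawn as diketo tautomer) | O=C(CC(=O)c1ccc(OCc2ccccc2)cc1)c1c(O)cc(OCc2ccccc2)cc1OCc1ccccc1 | intermediate
5 | (S)-4-benzyl-1,3-oxazolidin-2-one | O=C1N[C@@H](Cc2ccccc2)CO1 | starting material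
6 | bromoacetyl bromide | O=C(Br)CBr | starting material
7 | (4S)-4-benzyl-3-(bromoacetyl)-1,3-oxazolidin-2-one | O=C(CBr)N1[C@@H](Cc2ccccc2)COC1=O | intermediate
8 | (4S)-4-benzyl-3-{3-[2,4-bis(benzyloxy)-6-hydroxybenzoyl]-4-[4-(benzyloxy)phenyl]-4-oxobutanoyl}-1,3-oxazolidin-2-one (both epimers at the branching carbon) | O=C(CC(C(=O)c1ccc(OCc2ccccc2)cc1)C(=O)c1c(O)cc(OCc2ccccc2)cc1OCc1ccccc1)N1[C@@H](Cc2ccccc2)COC1=O | intermediate (not isolated)
9 | (4S)-4-benzyl-3-({5,7-bis(benzyloxy)-2-[4-(benzyloxy)phenyl]-4-oxo-4H-chromen-3-yl}acetyl)-1,3-oxazolidin-2-one | O=C(Cc1c(-c2ccc(OCc3ccccc3)cc2)oc2cc(OCc3ccccc3)cc(OCc3ccccc3)c2c1=O)N1[C@@H](Cc2ccccc2)COC1=O | intermediate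
10 | 4-(benzyloxy)benzaldehyde | O=Cc1ccc(OCc2ccccc2)cc1 | starting material
11 | O-trimethylsilyl ether of 12, (2R,3S) | O=C(N1[C@@H](Cc2ccccc2)COC1=O)[C@H](c1c(-c2ccc(OCc3ccccc3)cc2)oc2cc(OCc3ccccc3)cc(OCc3ccccc3)c2c1=O)[C@H](O[Si](C)(C)C)c1ccc(OCc2ccccc2)cc1 | intermediate (not isolated)
12 | (4S)-4-benzyl-3-[(2R,3S)-2-{5,7-bis(benzyloxy)-2-[4-(benzyloxy)phenyl]-4-oxo-4H-chromen-3-yl}-3-[4-(benzyloxy)phenyl]-3-hydroxypropanoyl]-1,3-oxazolidin-2-one | O=C(N1[C@@H](Cc2ccccc2)COC1=O)[C@H](c1c(-c2ccc(OCc3ccccc3)cc2)oc2cc(OCc3ccccc3)cc(OCc3ccccc3)c2c1=O)[C@H](O)c1ccc(OCc2ccccc2)cc1 | intermediate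
13 | (2R,3S)-2-{5,7-bis(benzyloxy)-2-[4-(benzyloxy)phenyl]-4-oxo-4H-chromen-3-yl}-3-[4-(benzyloxy)phenyl]-3-hydroxypropaneperoxoic acid | OOC(=O)[C@H](c1c(-c2ccc(OCc3ccccc3)cc2)oc2cc(OCc3ccccc3)cc(OCc3ccccc3)c2c1=O)[C@H](O)c1ccc(OCc2ccccc2)cc1 | intermediate (not isolated)
14 | (2R,3S)-2-{5,7-bis(benzyloxy)-2-[4-(benzyloxy)phenyl]-4-oxo-4H-chromen-3-yl}-3-[4-(benzyloxy)phenyl]-3-hydroxypropanoic acid | OC(=O)[C@H](c1c(-c2ccc(OCc3ccccc3)cc2)oc2cc(OCc3ccccc3)cc(OCc3ccccc3)c2c1=O)[C@H](O)c1ccc(OCc2ccccc2)cc1 | intermediate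
15 | methyl (2R,3S)-2-{5,7-bis(benzyloxy)-2-[4-(benzyloxy)phenyl]-4-oxo-4H-chromen-3-yl}-3-[4-(benzyloxy)phenyl]-3-hydroxypropanoate | COC(=O)[C@H](c1c(-c2ccc(OCc3ccccc3)cc2)oc2cc(OCc3ccccc3)cc(OCc3ccccc3)c2c1=O)[C@H](O)c1ccc(OCc2ccccc2)cc1 | intermediate
16 | methyl (2R,3S)-2-{5,7-bis(benzyloxy)-2-[4-(benzyloxy)phenyl]-4-oxo-4H-chromen-3-yl}-3-[4-(benzyloxy)phenyl]-3-[(trimethylsilyl)oxy]propanoate | COC(=O)[C@H](c1c(-c2ccc(OCc3ccccc3)cc2)oc2cc(OCc3ccccc3)cc(OCc3ccccc3)c2c1=O)[C@H](O[Si](C)(C)C)c1ccc(OCc2ccccc2)cc1 | intermediate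
17 | 3,5-bis(benzyloxy)phenol | Oc1cc(OCc2ccccc2)cc(OCc2ccccc2)c1 | starting material
18 | 3,5-bis(benzyloxy)-2-bromophenol | Oc1cc(OCc2ccccc2)cc(OCc2ccccc2)c1Br | intermediate
19 | [3,5-bis(benzyloxy)-2-bromophenoxy]trimethylsilane | C[Si](C)(C)Oc1cc(OCc2ccccc2)cc(OCc2ccccc2)c1Br | intermediate
20 | lithium 3,5-bis(benzyloxy)-2-(trimethylsilyl)phenoxide | [Li+].[O-]c1cc(OCc2ccccc2)cc(OCc2ccccc2)c1[Si](C)(C)C | intermediate (not isolated)
21 | 3,5-bis(benzyloxy)-2-(trimethylsilyl)phenyl trifluoromethanesulfonate | C[Si](C)(C)c1c(OCc2ccccc2)cc(OCc2ccccc2)cc1OS(=O)(=O)C(F)(F)F | intermediate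
22 | 3,5-bis(benzyloxy)benzyne | C1#CC(OCc2ccccc2)=CC(OCc2ccccc2)=C1 | intermediate (not isolated)
23 | caesium salt of the aryl anion formed by O-arylation (carbanion between the new ether oxygen and a benzyloxy group), (2R,3S) | COC(=O)[C@H](c1c(-c2ccc(OCc3ccccc3)cc2)oc2cc(OCc3ccccc3)cc(OCc3ccccc3)c2c1=O)[C@H](Oc1cc(OCc2ccccc2)cc(OCc2ccccc2)[c-]1)c1ccc(OCc2ccccc2)cc1.[Cs+] | intermediate (not isolated)
24 | (2S,3R)-5,7-bis(benzyloxy)-2-[4-(benzyloxy)phenyl]-3-{5,7-bis(benzyloxy)-2-[4-(benzyloxy)phenyl]-4-oxo-4H-chromen-3-yl}-2,3-dihydro-4H-chromen-4-one (2,3-trans) | O=C1c2c(OCc3ccccc3)cc(OCc3ccccc3)cc2O[C@H](c2ccc(OCc3ccccc3)cc2)[C@H]1c1c(-c2ccc(OCc3ccccc3)cc2)oc2cc(OCc3ccccc3)cc(OCc3ccccc3)c2c1=O | intermediate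
25 | (2S,3R)-5,7-dihydroxy-3-[5,7-dihydroxy-2-(4-hydroxyphenyl)-4-oxo-4H-chromen-3-yl]-2-(4-hydroxyphenyl)-2,3-dihydro-4H-chromen-4-one | O=C1c2c(O)cc(O)cc2O[C@H](c2ccc(O)cc2)[C@H]1c1c(-c2ccc(O)cc2)oc2cc(O)cc(O)c2c1=O | target

**Totals**
Total step count: 13.
Longest linear sequence: 9 steps (1, 2, 4, 5, 6, 7, 8, 12, 13).

**Steps most likely to fail**

1. Step 12 (new method).
- What may go wrong: once fluoride unmasks the oxygen, the aldolate may fragment by retro-aldol cleavage, or the ester enolate may expel the oxygen by beta-elimination, before an aryne is met. After O-arylation, the aryl anion may be quenched by internal transfer of the acidic C–H next to the ester instead of attacking the carbonyl group.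
- Fallback (known chemistry, from 15 back to 24): the two bonds are made one after the other, and the polarity of the C4–C4a bond formation is reversed. Alcohol 15 is O-arylated with retention by Chan–Lam coupling with commercial 3,5-bis(benzyloxy)phenylboronic acid (Cu(OAc)2, DMAP, 4 Å molecular sieves, O2, CH2Cl2, 23 °C). This coupling needs no alkoxide and gives the 3,5-bis(benzyloxy)phenyl ether F1. Me3SnOH in 1,2-dichloroethane at 70 °C cleaves the methyl ester without free base to the carboxylic acid F2. (CF3CO)2O in CH2Cl2 at 0 °C forms the mixed trifluoroacetic anhydride F3. This acylates one of the two equivalent positions ortho to the ether oxygen of the electron-rich ring (intramolecular Friedel–Crafts acylation) and delivers 24.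

2. Step 5.
- What may go wrong: the twisted, bulky flavonyl group and competing binding of magnesium to the chromone carbonyl may slow enolisation and catalyst turnover. They may also erode the anti selectivity of the addition.
- Fallback (from 9 back to 24): only the carbinol configuration is fixed in the aldol step, and C3 is set later by equilibration. The Evans boron syn-aldol (Bu2BOTf, i-Pr2NEt, CH2Cl2, −78 to 0 °C, then 10, oxidative work-up) passes through a closed Zimmerman–Traxler transition state. With the same auxiliary it should give the (2S,3S) syn adduct F4, which has the required carbinol configuration. The operations of steps 6 to 8 lead through the syn peroxy acid F5 to the syn hydroxy acid F6, the syn methyl ester F7 and the syn silyl ether F8. Annulation with 21 under the conditions of step 12 passes through the syn aryl anion F9 and gives the 2,3-cis (2S,3S) hexa-O-benzyl flavanone F10. Et3N in CH2Cl2 at 23 °C then equilibrates the enolisable C3 to the trans isomer 24.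

3. Step 4.
- What may go wrong: O-alkylation at the phenol or the enol oxygen, and loss of the auxiliary by acyl transfer from the reactive imide to the enolate oxygen or the phenoxide.
- Fallback (from 4 back to 9): the side chain is brought in as a robust ester and the auxiliary is attached only after the flavone ring exists. Diketone 4 is alkylated with tert-butyl bromoacetate (K2CO3, acetone, 23 °C) to the tert-butyl keto ester F11. CF3CO2H in CH2Cl2 at 23 °C both closes the pyranone ring and cleaves the tert-butyl ester, giving the flavon-3-ylacetic acid F12. Pivaloyl chloride and Et3N in THF at 0 °C form the mixed pivalic anhydride F13, which acylates 5 in the presence of LiCl to give 9.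

**Further compounds**
F1 | step 12 | methyl (2R,3S)-3-[3,5-bis(benzyloxy)phenoxy]-2-{5,7-bis(benzyloxy)-2-[4-(benzyloxy)phenyl]-4-oxo-4H-chromen-3-yl}-3-[4-(benzyloxy)phenyl]propanoate | COC(=O)[C@H](c1c(-c2ccc(OCc3ccccc3)cc2)oc2cc(OCc3ccccc3)cc(OCc3ccccc3)c2c1=O)[C@H](Oc1cc(OCc2ccccc2)cc(OCc2ccccc2)c1)c1ccc(OCc2ccccc2)cc1
F2 | step 12 | (2R,3S)-3-[3,5-bis(benzyloxy)phenoxy]-2-{5,7-bis(benzyloxy)-2-[4-(benzyloxy)phenyl]-4-oxo-4H-chromen-3-yl}-3-[4-(benzyloxy)phenyl]propanoic acid | OC(=O)[C@H](c1c(-c2ccc(OCc3ccccc3)cc2)oc2cc(OCc3ccccc3)cc(OCc3ccccc3)c2c1=O)[C@H](Oc1cc(OCc2ccccc2)cc(OCc2ccccc2)c1)c1ccc(OCc2ccccc2)cc1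
F3 | step 12 | mixed anhydride of F2 and trifluoroacetic acid | O=C(OC(=O)C(F)(F)F)[C@H](c1c(-c2ccc(OCc3ccccc3)cc2)oc2cc(OCc3ccccc3)cc(OCc3ccccc3)c2c1=O)[C@H](Oc1cc(OCc2ccccc2)cc(OCc2ccccc2)c1)c1ccc(OCc2ccccc2)cc1
F4 | step 5 | (4S)-4-benzyl-3-[(2S,3S)-2-{5,7-bis(benzyloxy)-2-[4-(benzyloxy)phenyl]-4-oxo-4H-chromen-3-yl}-3-[4-(benzyloxy)phenyl]-3-hydroxypropanoyl]-1,3-oxazolidin-2-one | O=C(N1[C@@H](Cc2ccccc2)COC1=O)[C@@H](c1c(-c2ccc(OCc3ccccc3)cc2)oc2cc(OCc3ccccc3)cc(OCc3ccccc3)c2c1=O)[C@H](O)c1ccc(OCc2ccccc2)cc1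
F5 | step 5 | (2S,3S)-2-{5,7-bis(benzyloxy)-2-[4-(benzyloxy)phenyl]-4-oxo-4H-chromen-3-yl}-3-[4-(benzyloxy)phenyl]-3-hydroxypropaneperoxoic acid | OOC(=O)[C@@H](c1c(-c2ccc(OCc3ccccc3)cc2)oc2cc(OCc3ccccc3)cc(OCc3ccccc3)c2c1=O)[C@H](O)c1ccc(OCc2ccccc2)cc1
F6 | step 5 | (2S,3S)-2-{5,7-bis(benzyloxy)-2-[4-(benzyloxy)phenyl]-4-oxo-4H-chromen-3-yl}-3-[4-(benzyloxy)phenyl]-3-hydroxypropanoic acid | OC(=O)[C@@H](c1c(-c2ccc(OCc3ccccc3)cc2)oc2cc(OCc3ccccc3)cc(OCc3ccccc3)c2c1=O)[C@H](O)c1ccc(OCc2ccccc2)cc1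
F7 | step 5 | methyl (2S,3S)-2-{5,7-bis(benzyloxy)-2-[4-(benzyloxy)phenyl]-4-oxo-4H-chromen-3-yl}-3-[4-(benzyloxy)phenyl]-3-hydroxypropanoate | COC(=O)[C@@H](c1c(-c2ccc(OCc3ccccc3)cc2)oc2cc(OCc3ccccc3)cc(OCc3ccccc3)c2c1=O)[C@H](O)c1ccc(OCc2ccccc2)cc1
F8 | step 5 | methyl (2S,3S)-2-{5,7-bis(benzyloxy)-2-[4-(benzyloxy)phenyl]-4-oxo-4H-chromen-3-yl}-3-[4-(benzyloxy)phenyl]-3-[(trimethylsilyl)oxy]propanoate | COC(=O)[C@@H](c1c(-c2ccc(OCc3ccccc3)cc2)oc2cc(OCc3ccccc3)cc(OCc3ccccc3)c2c1=O)[C@H](O[Si](C)(C)C)c1ccc(OCc2ccccc2)cc1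
F9 | step 5 | caesium salt of the aryl anion formed by O-arylation in the (2S,3S) series | COC(=O)[C@@H](c1c(-c2ccc(OCc3ccccc3)cc2)oc2cc(OCc3ccccc3)cc(OCc3ccccc3)c2c1=O)[C@H](Oc1cc(OCc2ccccc2)cc(OCc2ccccc2)[c-]1)c1ccc(OCc2ccccc2)cc1.[Cs+]
F10 | step 5 | (2S,3S)-5,7-bis(benzyloxy)-2-[4-(benzyloxy)phenyl]-3-{5,7-bis(benzyloxy)-2-[4-(benzyloxy)phenyl]-4-oxo-4H-chromen-3-yl}-2,3-dihydro-4H-chromen-4-one (2,3-cis) | O=C1c2c(OCc3ccccc3)cc(OCc3ccccc3)cc2O[C@H](c2ccc(OCc3ccccc3)cc2)[C@@H]1c1c(-c2ccc(OCc3ccccc3)cc2)oc2cc(OCc3ccccc3)cc(OCc3ccccc3)c2c1=O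
F11 | step 4 | tert-butyl 3-[2,4-bis(benzyloxy)-6-hydroxybenzoyl]-4-[4-(benzyloxy)phenyl]-4-oxobutanoate (racemic) | CC(C)(C)OC(=O)CC(C(=O)c1ccc(OCc2ccccc2)cc1)C(=O)c1c(O)cc(OCc2ccccc2)cc1OCc1ccccc1
F12 | step 4 | {5,7-bis(benzyloxy)-2-[4-(benzyloxy)phenyl]-4-oxo-4H-chromen-3-yl}acetic acid | OC(=O)Cc1c(-c2ccc(OCc3ccccc3)cc2)oc2cc(OCc3ccccc3)cc(OCc3ccccc3)c2c1=O
F13 | step 4 | mixed anhydride of F12 and pivalic acid | CC(C)(C)C(=O)OC(=O)Cc1c(-c2ccc(OCc3ccccc3)cc2)oc2cc(OCc3ccccc3)cc(OCc3ccccc3)c2c1=O
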